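The readings are calculated with constants of no real substance; scatter was added.

A small charge tempts you to a rule of thumb: divide it by the first rate and you have the time the flask needs. Take the north-west run in fractions of its Sub charge. Up to the first reading, a share 0.0405 /min of the charge turns into Prd each minute, so the rule promises the end after 24.7 min. But at 36 min, later than that, the share made is 36.3%, and already at 16 min the run holds half of what the straight line promises.

| flask | Sub | Rgt | Prd | time |
|---|---|---|---|---|
| north-west | 120 mM | 120 mM |  |  |
| east | 72.0 mM | 72.0 mM |  |  |
| north-east | 120 mM | 180 mM |  |  |
| south-east | 120 mM | 120 mM | 60.0 mM |  |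
| south | 120 mM | 120 mM |  | 140 min |

- north-west run (time / min: [Prd] / mM): 1.4: 6.8; 3.2: 13.8; 7.2: 23.8; 16: 37.1; 36: 43.6
- east run (time / min: [Prd] / mM): 1.4: 3.8; 3.2: 5.6; 7.2: 10.3; 16: 16.5; 36: 20.8
- north-east run (time / min: [Prd] / mM): 1.4: 9.3; 3.2: 18.5; 7.2: 31.4; 16: 46.5; 36: 53.5
- south-east run (time / min: [Prd] / mM): 1.4: 66.4; 3.2: 72.4; 7.2: 83.6; 16: 96.4; 36: 104.1

(each reading ± 0.6 mM)

- Overall: Sub + Rgt -> Prd.
- Constant volume, constant temperature.
- Bound and free are read together.
- "The second partner" is Rgt.
- An order is taken over about fifteen percent of the charge, up and down.

* the power of [Sub] that the first rate follows, about the charge of the north-west run; measure it at two percent of Sub made into Prd (one fixed amount of Prd, the same in the runs compared)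
* the power of [Rgt] that the first rate follows, about the charge of the north-west run; measure it at two percent of Sub made into Prd
* Prd in the south run at 140 min, as a share of the Sub charged

Added Prd changes little: the south-east run, charged with Prd at 50.0% of its Sub, gains 36.8% of its Sub by 36 min, and the north-west run gains 36.3%. So follow one Sub molecule, and suppose that each minute it has two roads: into Prd, or astray by a side reaction. Treat the fading of the rate as steady, and it tells you the chance per minute of taking either road. In the north-west run, the mean rate up to 3.2 min against the mean rate from 7.2 min to 16 min gives a fade of 0.105 /min. Adding to the last reading the tail that this fade still allows, I reckon the fork share, the selectivity for Prd, at 37.1%. The rest of the fade is the astray chance, the chance per minute that a Sub molecule leaves by the side road: 0.0660 /min. The south run has the north-west charge, and 140 min is 14.7 fade times, so my figure for it is that fork share.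

The forecast gives 0.95 for Sub (0.7 to 1.2), 0.75 for Rgt (0.55 to 0.95) and 39.5% for the south run (37% to 44%), which is above my figure; it says that the south run “should plateau at about 47 mM”.

The flask gives Prd at 37.2% of the Sub charged in the south run at 140 min, with orders 1.1 in Sub and 0.78 in Rgt.

    Sub ⇌ Int, settled at all times (0.3270)
    Int + Rgt → Prd (2.232 /M/min)
    2 Rgt ⇌ Rgt2, settled at all times (3.390 /M)
    Sub → E (0.08160 /min)

The south-east run reaches a quarter of its Sub charge as new Prd at 10.4 min, the north-west run at 10.4 min, and the fork share counts on those two times being equal. Now take the north-east run, with the same Sub charge as the north-west run. Its rate where two percent of the Sub has turned gives a chance into Prd of 0.0549 /min; against the astray chance 0.0660 /min its fork share is 45.4%, so a quarter should come at 6.62 min, and the north-east run reaches it at 6.61 min.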